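The data are simulated for an exercise; noise was put on by code.

At 60.0 min in the dawn run there is more left-handed product (47.0%) than right-handed product (24.7%), yet the left-handed and right-handed substrate stand close, at 12.2% and 13.7%. I read this as a dynamic kinetic resolution, with the reagent and the single-handed free catalyst turning each substrate into the product of its own hand and the racemization catalyst turning the two substrates into each other.

| setting | dawn | spring | midnight | alpha | theta | gamma |
|---|---|---|---|---|---|---|
| left-handed substrate | 0.038 M | 0.038 M | 0.038 M | 0.038 M | 0.038 M | 0.038 M |
| right-handed substrate | 0.038 M | 0.038 M | 0.038 M | 0.038 M | 0.038 M | 0.038 M |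
| reagent | 0.14 M | 0.16 M | 0.27 M | 0.110 M | 0.170 M | 0.260 M |
| free catalyst | 76 µM | 76 µM | 76 µM | 76 µM | 76 µM | 76 µM |
| racemization catalyst | 1.2 mM | 1.2 mM | 1.2 mM | 1.2 mM | 1.2 mM | 1.2 mM |
| remark | run made earlier | run made earlier | run made earlier |  |  |  |
| time |  |  |  | 2.0 h | 2.0 h | 2.0 h |

| run | time / min | left-handed product / % | left-handed substrate / % | right-handed product / % | right-handed substrate / % |
|---|---|---|---|---|---|
| dawn | 5.00 | 8.0 | 42.2 | 3.6 | 44.6 |
| dawn | 15.0 | 21.2 | 33.1 | 12.1 | 35.1 |
| dawn | 30.0 | 35.0 | 23.1 | 17.7 | 25.4 |
| dawn | 40.0 | 39.9 | 20.0 | 21.7 | 21.7 |
| dawn | 60.0 | 47.0 | 12.2 | 24.7 | 13.7 |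
| spring | 5.00 | 10.8 | 40.6 | 4.7 | 42.8 |
| spring | 10.0 | 17.4 | 32.7 | 8.9 | 37.8 |
| spring | 15.0 | 23.9 | 28.5 | 12.5 | 33.1 |
| spring | 30.0 | 35.3 | 20.6 | 20.4 | 22.0 |
| spring | 60.0 | 49.9 | 8.7 | 27.3 | 9.3 |
| midnight | 5.00 | 17.2 | 35.8 | 8.3 | 39.5 |
| midnight | 15.0 | 34.1 | 20.7 | 20.7 | 26.6 |
| midnight | 30.0 | 48.9 | 9.5 | 27.8 | 13.8 |
| midnight | 40.0 | 55.2 | 7.4 | 29.9 | 8.4 |
| midnight | 60.0 | 59.9 | 2.1 | 34.0 | 5.1 |

(standard deviation of a reading: 1 percentage point)

- free catalyst is single-handed; left-handed substrate and right-handed substrate are mirror images of each other, charged as a racemate, each of them at the stated concentration

- which of these there is most of at the end, counted by the substrate in it, alpha (right-handed substrate / left-handed substrate / left-handed product / right-handed product)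
- which of these there is most of at the end, counted by the substrate in it, theta (right-handed substrate / left-handed substrate / left-handed product / right-handed product)
- which of these there is most of at the end, counted by the substrate in it, gamma (right-handed substrate / left-handed substrate / left-handed product / right-handed product)
- amount of the one of these that there is most of at the end, in percent of the left-handed substrate and right-handed substrate together charged, alpha
- amount of the one of these that there is most of at the end, in percent of the left-handed substrate and right-handed substrate together charged, theta
- amount of the one of these that there is most of at the end, in percent of the left-handed substrate and right-handed substrate together charged, gamma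

I keep the books on the substrate pair. Alpha holds less reagent than theta or gamma, but its 0.110 M is still more than the 0.0760 M of the pair, so if one mole of reagent is spent per mole of the pair, the pair is the limiting reagent in alpha, and the same holds with more room in theta and gamma. Each mole of the pair has three possible entries: left-handed product, right-handed product, or substrate still unconverted. In the midnight run at 60.0 min the four readings add up to 101%, so the books close within the scatter.

The zero of my scale is the even split, a fraction 0.5 of the products on each hand, which is what mirror images give without any preference. The last readings of the three runs together give 64.6%: this is the left share, the part of both products that is left-handed product. It stands 15 percentage points above the zero. The left share reads 65.6% in the dawn run and 63.8% in the midnight run, though the reagent there is twice as much. So my rule, with the charges of the pair and of both catalysts held as in these runs, is that left-handed product equals the left share times the part of the pair converted. The midnight run, close to gamma in reagent, has 7.20% of the pair unconverted at 60.0 min, so I expect gamma at 2.0 h to stand a little under 64.6%.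

The forecast names left-handed product for alpha, theta and gamma, at 53%, 61% and 64%, and calls the product ratio “independent of reagent”.

The flask gives left-handed product in each, at 53.8%, 61.6% and 63.5%, so the forecast held.

    reagent + free catalyst + left-handed substrate → free catalyst + left-handed product (k = 63.1 L² mol⁻² s⁻¹)
    reagent + free catalyst + right-handed substrate → free catalyst + right-handed product (k = 31.0 L² mol⁻² s⁻¹)
    left-handed substrate + racemization catalyst ⇌ right-handed substrate + racemization catalyst, rate k3*[racemization catalyst]*[left-handed substrate] forward; the back reaction follows from the equilibrium constant (k = 1.38 L mol⁻¹ s⁻¹)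
    racemization catalyst ⇌ dormant form (K = 0.106, k = 0.00639 s⁻¹)
    reagent → decomposition product (k = 3.66 × 10⁻⁷ s⁻¹)

On gamma the ledger books 64.6% of the converted pair, which is 64.1%, against the 63.5% computed. Gamma ends above alpha, and the difference in reagent may be called the main reason: with the reagent of alpha, gamma gives 53.8% instead of 63.5%. The entry that differs is the unconverted pair, 18.3% in alpha against 0.708% in gamma.

The neighbour of theta with 0.043 M of reagent holds less reagent than pair, so there the reagent is the entry to book: its whole charge at the left share comes to 36.5% of the pair, and the part spent, with 24% still there, to 27.6%. Computed, that flask ends with 28.4% of left-handed product and 14.2% of right-handed product.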